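**Retrosynthetic overview**
1. Icetexane numbering: ring A = C1–C5 + C10; ring B (seven-membered) = C5, C6, C7, C8, C9, C20, C10; C8, C9, C11–C14 = arene/quinone. Komaroviquinone ⇒ trimethoxyarene silyl ketal (last step: desilylation and oxidative demethylation of the C11/C14 pair).
2. Ring A is cut at C4–C5: 6-exo radical cyclization of a C4 tertiary radical (H-atom transfer to the C3=C4 alkene of a 4-methylpent-3-enyl chain on C10) onto the C5=C6 alkene of a benzo-fused 8-oxabicyclo[3.2.1]octadiene.
3. Enabling feature: the C7–O–C10 ketal bridge, i.e. the five-membered ring O/C10/C5/C6/C7. It strains C5=C6, leaves only the exo face of C5 open to the chain on bridgehead C10, and turns the trans A/B junction into a cis annulation onto that five-membered ring.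
4. Ring B and the bridge are cut together at C7–C8 (aryllithium onto a butenolide carbonyl, alkoxide trapped as silyl ketal). The butenolide comes from an α-hydroxy aldehyde and Ph3P=C=C=O; C9–C20 comes from an aryllithium and an epoxide from Sharpless epoxidation, the only source of chirality (C10).
5. Order of ring formation: arene (bought) → butenolide (future oxa-bridge ring) → ring B → ring A → quinone oxidation level.

Key step: step 12

Remark: the final oxidation is assumed to give the para-quinone from the C11/C14 dimethoxy pair, and the hemiketal is drawn in its closed form.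

**Step 1**
Reactants: 1 1,2,4-trimethoxybenzene
Product: 3 2-(2,3,6-trimethoxyphenyl)propan-2-ol, via aryllithium 2 (not isolated)
Conditions: n-BuLi, THF, 0 °C → rt; acetone, −78 °C → rt
Reagents that add atoms: acetone CC(C)=O
Why: Directed ortho-lithiation at the CH flanked by two methoxy groups, then 1,2-addition of the aryllithium to acetone; no stereocentre is formed.

**Step 2**
Reactants: 3 2-(2,3,6-trimethoxyphenyl)propan-2-ol
Product: 4 1,2,4-trimethoxy-3-(propan-2-yl)benzene
Conditions: Et3SiH, CF3CO2H, CH2Cl2, 0 °C → rt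
Reagents that add atoms: none
Why: Ionic hydrogenation, in which acid ionizes the tertiary benzylic alcohol to a cation stabilized by two ortho methoxy groups and the silane delivers hydride.

**Step 3**
Reactants: 4 1,2,4-trimethoxy-3-(propan-2-yl)benzene
Product: 5 1-bromo-2,4,5-trimethoxy-3-(propan-2-yl)benzene
Conditions: NBS, MeCN, 0 °C → rt, dark
Reagents that add atoms: N-bromosuccinimide O=C1CCC(=O)N1Br
Why: Electrophilic aromatic bromination, expected at the CH that is ortho to one methoxy group and para to another (the future C8), leaving the future C9–H as the only ring hydrogen.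

**Step 4**
Reactants: 6 5-bromo-2-methylpent-2-ene; 7 prop-2-yn-1-ol
Product: 9 6-methyl-2-methylidenehept-5-en-1-ol, via Grignard reagent 8 (not isolated)
Conditions: Mg, THF, rt; then 7 (0.45 equiv), CuI (10 mol %), THF/Et2O, 0 °C → rt; aq. NH4Cl
Reagents that add atoms: none
Why: Copper-catalysed carbomagnesiation of the magnesium propargylic alkoxide, in which the alkyl group adds to the internal alkyne carbon through a five-membered chelated alkenylmagnesium that is protonated on work-up.

**Step 5**
Reactants: 9 6-methyl-2-methylidenehept-5-en-1-ol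
Product: 10 [(2R)-2-(4-methylpent-3-en-1-yl)oxiran-2-yl]methanol
Conditions: Ti(OiPr)4 (10 mol %), D-(−)-diethyl tartrate (12 mol %), t-BuOOH, 4 Å molecular sieves, CH2Cl2, −20 °C
Reagents that add atoms: tert-butyl hydroperoxide CC(C)(C)OO
Why: Sharpless asymmetric epoxidation, which is directed by the allylic hydroxyl (the remote trisubstituted alkene is left alone) and sets the quaternary C10 by reagent control, the D-(−)-tartrate being the one expected to give the (R)-epoxy alcohol.

**Step 6**
Reactants: 10 [(2R)-2-(4-methylpent-3-en-1-yl)oxiran-2-yl]methanol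
Product: 11 tert-butyl(dimethyl){[(2S)-2-(4-methylpent-3-en-1-yl)oxiran-2-yl]methoxy}silane
Conditions: TBSCl, imidazole, CH2Cl2, 0 °C → rt
Reagents that add atoms: tert-butyl(chloro)dimethylsilane CC(C)(C)[Si](C)(C)Cl
Why: Standard silylation of the primary alcohol; the descriptor changes by priority only, the stereocentre is untouched.

**Step 7**
Reactants: 5 1-bromo-2,4,5-trimethoxy-3-(propan-2-yl)benzene; 11 tert-butyl(dimethyl){[(2S)-2-(4-methylpent-3-en-1-yl)oxiran-2-yl]methoxy}silane
Product: 13 (2S)-1-[2-bromo-3,5,6-trimethoxy-4-(propan-2-yl)phenyl]-2-({[tert-butyl(dimethyl)silyl]oxy}methyl)-6-methylhept-5-en-2-ol, via aryllithium 12 (not isolated)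
Conditions: LDA, THF, −78 °C; then 11, BF3·OEt2 (2 equiv), −78 °C
Reagents that add atoms: none
Why: LDA removes the only ring hydrogen, acidified by the flanking bromine and methoxy group (future C9), and the aryllithium opens the Lewis-acid-activated epoxide at its CH2 terminus (SN2), forming C9–C20 without touching the C10 stereocentre.

**Step 8**
Reactants: 13 the silyl ether from step 7
Product: 14 (2S)-2-{[2-bromo-3,5,6-trimethoxy-4-(propan-2-yl)phenyl]methyl}-6-methylhept-5-ene-1,2-diol
Conditions: Bu4NF, THF, 0 °C → rt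
Reagents that add atoms: none
Why: Fluoride cleavage of the primary silyl ether; aryl bromide, tertiary alcohol and alkene are inert.

**Step 9**
Reactants: 14 the diol from step 8
Product: 15 (2S)-2-{[2-bromo-3,5,6-trimethoxy-4-(propan-2-yl)phenyl]methyl}-2-hydroxy-6-methylhept-5-enal
Conditions: SO3·pyridine, DMSO, i-Pr2NEt, CH2Cl2, 0 °C
Reagents that add atoms: none
Why: Parikh–Doering oxidation, which oxidizes only the primary carbinol and avoids glycol cleavage; the α-carbon is quaternary, so it cannot epimerize.

**Step 10**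
Reactants: 15 the α-hydroxy aldehyde from step 9
Product: 17 (5S)-5-{[2-bromo-3,5,6-trimethoxy-4-(propan-2-yl)phenyl]methyl}-5-(4-methylpent-3-en-1-yl)furan-2(5H)-one, via ester ylide 16 (not isolated)
Conditions: Ph3P=C=C=O, toluene, 110 °C
Reagents that add atoms: (triphenylphosphoranylidene)ketene O=C=C=P(c1ccccc1)(c1ccccc1)c1ccccc1
Why: Bestmann-ylide butenolide synthesis, in which the tertiary alcohol adds to the ketene to give an ester-stabilized ylide that closes onto the neighbouring aldehyde by intramolecular Wittig reaction, bringing in C6 and C7 with the cis C5=C6 alkene fixed by the ring.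

**Step 11**
Reactants: 17 the butenolide from step 10
Product: 20 triethyl{[(5R,8S)-1,2,4-trimethoxy-8-(4-methylpent-3-en-1-yl)-3-(propan-2-yl)-8,9-dihydro-5H-5,8-epoxybenzo[7]annulen-5-yl]oxy}silane, via aryllithium 18 (not isolated), via lithium hemiketalate 19 (not isolated)
Conditions: t-BuLi (2.1 equiv), THF/Et2O, −100 °C; then Et3SiOTf, −78 → 0 °C
Reagents that add atoms: triethylsilyl trifluoromethanesulfonate CC[Si](CC)(CC)OS(=O)(=O)C(F)(F)F
Why: Parham cyclization, in which bromine–lithium exchange outruns carbonyl attack at −100 °C and the C8 aryllithium adds 1,2 to the lactone carbonyl (six-membered transition state through the ring oxygen), forming C7–C8, ring B and the C7–O–C10 bridge at once; the tetrahedral lithium alkoxide, persistent at low temperature, is silylated on oxygen, and the C7 configuration is dictated by the bridge from C10.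

**Step 12**
Reactants: 20 the bridged silyl ketal from step 11 (icetexane numbering: 7R,10S)
Product: 21 (5S,7R,10S)-7,10-epoxy-11,12,14-trimethoxy-7-(triethylsilyloxy)icetexa-8,11,13-triene
Conditions: Mn(dpm)3 (20 mol %; dpm = dipivaloylmethanate), PhSiH3 (slow addition), t-BuOOH, i-PrOH (0.005 M), rt, argon
Reagents that add atoms: none
Why: H-atom transfer from the manganese hydride (from Mn(dpm)3 and PhSiH3) to C3 of the trisubstituted C3=C4 alkene gives the tertiary C4 radical, which adds 6-exo-trig to C5 of the strained C5=C6 alkene; the secondary C6 radical is reduced by a second H-atom transfer, so quaternary C4, the C4–C5 bond, ring A and the C5 stereocentre arise in one operation. The closest known reaction type is the Mukaiyama-type (metal-hydride H-atom-transfer) reductive radical cyclization of dienes onto non-conjugated alkenes. Ring A closes in the 6-exo-trig mode from a tether on bridgehead C10 to the adjacent alkene carbon, which gives a ring cis-fused to the five-membered ring O/C10/C5/C6/C7. C5 is under substrate control: the C7–O–C10 bridge leaves the exo face (syn to the bridging oxygen) open and the benzo bridge (C20, C9, C8) blocks the endo face, so C4 enters exo and H-5 ends anti to the C10–O bond, the A/B-trans relationship of the target; C10 and C7 are untouched. The step needs H-atom transfer to the trisubstituted alkene in preference to C5=C6 (tertiary over secondary radical) and ring closure faster than reduction of the open-chain radical; alkene strain, the two allylic C–O bonds that make C5=C6 a better partner for the nucleophilic radical, high dilution and slow silane addition should secure this.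

**Step 13**
Reactants: 21 the tetracyclic silyl ketal from step 12
Product: 23 komaroviquinone, via hemiketal 22 (not isolated)
Conditions: 1 M aq. HCl, MeCN, rt; then (NH4)2Ce(NO3)6, MeCN/H2O, 0 °C
Reagents that add atoms: water O
Why: Acid cleavage of the silyl ketal, then oxidative demethylation by tetravalent cerium of the para-disposed C11/C14 methoxy pair to the quinone (oxygens from water, C12–OMe kept); the C7 hemiketal can only exist bridged to C10, so its configuration is thermodynamically fixed.

**Compound list**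
1 | 1,2,4-trimethoxybenzene | COc1ccc(OC)c(OC)c1 | starting material
2 | (2,3,6-trimethoxyphenyl)lithium | [Li]c1c(OC)ccc(OC)c1OC | intermediate
3 | 2-(2,3,6-trimethoxyphenyl)propan-2-ol | COc1ccc(OC)c(C(C)(C)O)c1OC | intermediate
4 | 1,2,4-trimethoxy-3-(propan-2-yl)benzene | COc1ccc(OC)c(C(C)C)c1OC | intermediate
5 | 1-bromo-2,4,5-trimethoxy-3-(propan-2-yl)benzene | COc1cc(Br)c(OC)c(C(C)C)c1OC | intermediate
6 | 5-bromo-2-methylpent-2-ene | CC(C)=CCCBr | starting material
7 | prop-2-yn-1-ol | C#CCO | starting material
8 | (4-methylpent-3-en-1-yl)magnesium bromide | CC(C)=CCC[Mg]Br | intermediate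
9 | 6-methyl-2-methylidenehept-5-en-1-ol | C=C(CO)CCC=C(C)C | intermediate
10 | [(2R)-2-(4-methylpent-3-en-1-yl)oxiran-2-yl]methanol | C1O[C@@]1(CO)CCC=C(C)C | intermediate
11 | tert-butyl(dimethyl){[(2S)-2-(4-methylpent-3-en-1-yl)oxiran-2-yl]methoxy}silane | C1O[C@@]1(CO[Si](C)(C)C(C)(C)C)CCC=C(C)C | intermediate
12 | [2-bromo-3,5,6-trimethoxy-4-(propan-2-yl)phenyl]lithium | COc1c([Li])c(Br)c(OC)c(C(C)C)c1OC | intermediate
13 | (2S)-1-[2-bromo-3,5,6-trimethoxy-4-(propan-2-yl)phenyl]-2-({[tert-butyl(dimethyl)silyl]oxy}methyl)-6-methylhept-5-en-2-ol | COc1c(OC)c(C(C)C)c(OC)c(Br)c1C[C@@](CO[Si](C)(C)C(C)(C)C)(O)CCC=C(C)C | intermediate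
14 | (2S)-2-{[2-bromo-3,5,6-trimethoxy-4-(propan-2-yl)phenyl]methyl}-6-methylhept-5-ene-1,2-diol | COc1c(OC)c(C(C)C)c(OC)c(Br)c1C[C@@](CO)(O)CCC=C(C)C | intermediate
15 | (2S)-2-{[2-bromo-3,5,6-trimethoxy-4-(propan-2-yl)phenyl]methyl}-2-hydroxy-6-methylhept-5-enal | COc1c(OC)c(C(C)C)c(OC)c(Br)c1C[C@@](C=O)(O)CCC=C(C)C | intermediate
16 | (triphenylphosphoranylidene)acetate ester of 15 at the tertiary oxygen | COc1c(OC)c(C(C)C)c(OC)c(Br)c1C[C@@](C=O)(OC(=O)C=P(c1ccccc1)(c1ccccc1)c1ccccc1)CCC=C(C)C | intermediate
17 | (5S)-5-{[2-bromo-3,5,6-trimethoxy-4-(propan-2-yl)phenyl]methyl}-5-(4-methylpent-3-en-1-yl)furan-2(5H)-one | COc1c(OC)c(C(C)C)c(OC)c(Br)c1C[C@]1(C=CC(=O)O1)CCC=C(C)C | intermediate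
18 | aryllithium of 17 (lithium in place of bromine at C8) | COc1c(OC)c(C(C)C)c(OC)c([Li])c1C[C@]1(C=CC(=O)O1)CCC=C(C)C | intermediate
19 | lithium (7S,10S)-bridged hemiketalate (benzo-fused 8-oxabicyclo[3.2.1]octadiene, O–Li on C7, chain on C10, C5=C6 alkene) | COc1c(OC)c(C(C)C)c(OC)c2c1C[C@@]3(CCC=C(C)C)C=C[C@]2(O[Li])O3 | intermediate
20 | triethyl{[(5R,8S)-1,2,4-trimethoxy-8-(4-methylpent-3-en-1-yl)-3-(propan-2-yl)-8,9-dihydro-5H-5,8-epoxybenzo[7]annulen-5-yl]oxy}silane (icetexane numbering 7R,10S) | COc1c(OC)c(C(C)C)c(OC)c2c1C[C@@]3(CCC=C(C)C)C=C[C@]2(O[Si](CC)(CC)CC)O3 | intermediate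
21 | (5S,7R,10S)-7,10-epoxy-11,12,14-trimethoxy-7-(triethylsilyloxy)icetexa-8,11,13-triene | COc1c(OC)c(C(C)C)c(OC)c2c1C[C@@]13CCCC(C)(C)[C@@H]1C[C@]2(O[Si](CC)(CC)CC)O3 | intermediate
22 | (5S,7S,10S)-7,10-epoxy-11,12,14-trimethoxyicetexa-8,11,13-trien-7-ol | COc1c(OC)c(C(C)C)c(OC)c2c1C[C@@]13CCCC(C)(C)[C@@H]1C[C@]2(O)O3 | intermediate
23 | komaroviquinone, (5S,7S,10S) | COC1=C(C(C)C)C(=O)C2=C(C[C@@]34CCCC(C)(C)[C@@H]3C[C@]2(O)O4)C1=O | target

**Step count:** 13 steps in total. Longest linear sequence: 10 steps (steps 1, 2, 3, 7, 8, 9, 10, 11, 12, 13 from 1,2,4-trimethoxybenzene).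

**Steps most likely to fail**

1. Step 12. The open-chain C4 radical may be reduced (plain hydrogenation of the side chain), or H-atom transfer to the strained C5=C6 alkene may compete, before the 6-exo closure onto a non-conjugated alkene takes place. Fallback, from 20 back to 21: the radical is generated by a tin-hydride chain instead, where the H-donor concentration is set by syringe-pump addition. Mukaiyama hydration of the trisubstituted alkene (Co(acac)2, PhSiH3, O2, i-PrOH; oxygen trapping is much faster than ring closure) should give the tertiary alcohol F1. Acylation with methyl chlorooxoacetate (pyridine, DMAP) should give the tert-alkyl methyl oxalate F2. Bu3SnH and AIBN in toluene at 110 °C, added slowly, should fragment the oxalate to the same C4 radical, which closes 6-exo on the exo face and is reduced by the stannane to 21.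

2. Step 7. The ortho-bromo aryllithium may lose lithium bromide (aryne formation) before it opens the hindered 2,2-disubstituted epoxide, or the Lewis acid may rearrange the epoxide. Fallback, from 5 back to 13: a softer aryl-copper nucleophile without Lewis acid. LDA at −78 °C followed at once by iodine should give 1-bromo-2-iodo-3,4,6-trimethoxy-5-(propan-2-yl)benzene F3. Selective iodine–magnesium exchange with i-PrMgCl·LiCl at −40 °C should give [2-bromo-3,5,6-trimethoxy-4-(propan-2-yl)phenyl]magnesium chloride F4, which is stable toward elimination at that temperature. CuI-catalysed (10 mol %) opening of epoxide 11 at its CH2 terminus should then give 13.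

3. Step 11. The aryllithium may add in conjugate fashion to the butenolide (five-membered ring to C5), or the tetrahedral lithium alkoxide may collapse by ring-opening before it is silylated. Fallback, from 13 back to 22: intermolecular acylation, aldol ring closure and thermodynamic ketalization.
   - Deprotonation (n-BuLi), bromine–lithium exchange (t-BuLi, −78 °C) and acylation with N-methoxy-N-methylacetamide should give the aryl methyl ketone F5.
   - Bu4NF should give the diol F6, and Parikh–Doering oxidation the keto aldehyde F7.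
   - Intramolecular aldol condensation of the methyl ketone (C6) onto the C5 aldehyde (KOH, MeOH) should close ring B as the cis γ-hydroxy enone F8.
   - Acid-catalysed ketalization (PPTS, HC(OMe)3, MeOH) should give the bridged methyl ketal F9.
   - The H-atom-transfer cyclization of step 12 should give the tetracyclic methyl ketal F10.
   - Aqueous acid should hydrolyse F10 to 22, which is oxidized as in step 13.

**Further compounds**
F1 | step 12 | tertiary alcohol from hydration of 20: silyl ketal 20 with a 4-hydroxy-4-methylpentyl chain on C10 | COc1c(OC)c(C(C)C)c(OC)c2c1C[C@@]3(CCCC(C)(C)O)C=C[C@]2(O[Si](CC)(CC)CC)O3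
F2 | step 12 | methyl oxalate of F1 at the tertiary oxygen | COc1c(OC)c(C(C)C)c(OC)c2c1C[C@@]3(CCCC(C)(C)OC(=O)C(=O)OC)C=C[C@]2(O[Si](CC)(CC)CC)O3
F3 | step 7 | 1-bromo-2-iodo-3,4,6-trimethoxy-5-(propan-2-yl)benzene | COc1c(I)c(Br)c(OC)c(C(C)C)c1OC
F4 | step 7 | [2-bromo-3,5,6-trimethoxy-4-(propan-2-yl)phenyl]magnesium chloride | COc1c([Mg]Cl)c(Br)c(OC)c(C(C)C)c1OC
F5 | step 11 | 1-{2-[(2S)-2-({[tert-butyl(dimethyl)silyl]oxy}methyl)-2-hydroxy-6-methylhept-5-en-1-yl]-3,4,6-trimethoxy-5-(propan-2-yl)phenyl}ethan-1-one | COc1c(OC)c(C(C)C)c(OC)c(C(C)=O)c1C[C@@](CO[Si](C)(C)C(C)(C)C)(O)CCC=C(C)C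
F6 | step 11 | 1-{2-[(2S)-2-hydroxy-2-(hydroxymethyl)-6-methylhept-5-en-1-yl]-3,4,6-trimethoxy-5-(propan-2-yl)phenyl}ethan-1-one | COc1c(OC)c(C(C)C)c(OC)c(C(C)=O)c1C[C@@](CO)(O)CCC=C(C)C
F7 | step 11 | (2S)-2-{[2-acetyl-3,5,6-trimethoxy-4-(propan-2-yl)phenyl]methyl}-2-hydroxy-6-methylhept-5-enal | COc1c(OC)c(C(C)C)c(OC)c(C(C)=O)c1C[C@@](C=O)(O)CCC=C(C)C
F8 | step 11 | (8S)-8-hydroxy-1,2,4-trimethoxy-8-(4-methylpent-3-en-1-yl)-3-(propan-2-yl)-8,9-dihydro-5H-benzo[7]annulen-5-one | COc1c(OC)c(C(C)C)c(OC)c2c1C[C@@](O)(CCC=C(C)C)C=CC2=O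
F9 | step 11 | (5S,8S)-1,2,4,5-tetramethoxy-8-(4-methylpent-3-en-1-yl)-3-(propan-2-yl)-8,9-dihydro-5H-5,8-epoxybenzo[7]annulene | COc1c(OC)c(C(C)C)c(OC)c2c1C[C@@]3(CCC=C(C)C)C=C[C@]2(OC)O3
F10 | step 11 | (5S,7S,10S)-7,10-epoxy-7,11,12,14-tetramethoxyicetexa-8,11,13-triene | COc1c(OC)c(C(C)C)c(OC)c2c1C[C@@]13CCCC(C)(C)[C@@H]1C[C@]2(OC)O3
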